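(The numbers are made up; what happens was integrated by code.)

Freeze [starting material] at its solubility and reckon the share of target from that.

    starting material + starting material ⇌ target (K1 = 57 M⁻¹, k1 = 3.8 M⁻¹ h⁻¹, Ea1 = 68.0 kJ mol⁻¹, ΔH1 = −29.0 kJ mol⁻¹)
    target → over-reaction product (k2 = 0.15 h⁻¹, Ea2 = 94.0 kJ mol⁻¹)
    solid substrate ⇌ starting material, rate k3*(cs3 - [starting material]) while solid is left; crystals form when [starting material] > cs3 (cs3 = 3.9 mM, k3 = 2.3 h⁻¹)
    (constants at 20 °C)

the same everywhere: solid substrate 0.050 M; time 50 h

|  | temperature |
|---|---|
| cedar | 20 °C |
| elm | −40 °C |
| birch | 50 °C |
| oak | −10 °C |

- a species is counted by the solid substrate in it: one target or over-reaction product counts as two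
- where a step has two of a species, its rate is k times that concentration squared, and two are used at each turn
- given per volume of solution although it is solid: solid substrate
- the constants hold at 20 °C; other temperatures follow from the activation energies and enthalpies
- at the start none of the solid substrate is in solution
- what has only dissolved of solid substrate counts as not reacted

* the flask that comes out highest in share of target in all that became target or over-reaction product, or "all alike" when all lie within 1.5 percentage points (cedar / elm / birch / oak / all alike)
* share of target in all that became target or over-reaction product, cedar
* share of target in all that became target or over-reaction product, elm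
* share of target in all that became target or over-reaction product, birch
* share of target in all that became target or over-reaction product, oak

**Frozen feed.** I took [starting material] as constant at 3.9 mM, because the dissolving time of 0.435 h is far shorter than the run of 50 h. Target was then fed at a steady rate. The size of that rate cancelled in the share, which is the selectivity of the flask.

**From below.** Over-reaction product is k2 times the time integral of [target]. While [target] does not fall, that integral stays below [target] times the run. So the share was at least one over one plus k2 times the run, which gave 11.8 % for cedar. For elm, the rise of K from 57 M⁻¹ to 1220 M⁻¹ measured the temperature step. Scaled by the ratio of Ea2 to dH1, it gave k2 = 7.34 × 10⁻⁶ h⁻¹, and so a bound of >99.9 %.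

**From above.** In cedar, target is lost by return and by going on, at 0.217 h⁻¹ together, so [target] approached its level exponentially, with a time constant of 4.62 h. The feed also started late, by a lag of 0.652 h. I named the overrun number k2 times the run less time constant and lag, and for cedar it came to 6.71. One over one plus it gave 13.0 %, the top of my cedar bracket. Elm's lower bound already stood above that. I reckoned no bracket for oak.

**The forecast.** It named elm highest, with cedar 12.8 %, elm >99.9 %, birch 0.37 % and oak 95.5 %, holding that “target settles at a small steady level while over-reaction product keeps piling up”. Its cedar value lay inside my bracket.

**Steady target.** The simulation put elm highest, with cedar 13.0 % against my 13.0 %, elm >99.9 %, birch 0.375 % and oak 95.6 %. In birch the relaxation half-life of the first step, both ways together, was 0.204 h against the run of 50 h, and at 23.2 h target was made 1.00 times as fast as it was used up. With k2 scaled to 5.38 h⁻¹, k1 scaled to 50.7 M⁻¹ h⁻¹ and k3 unchanged, the overrun number of birch was 265, which gave 0.376 % where birch stood at 0.375 %.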